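## The problem

The target is a heliangolide-type germacranolide. Germacrane numbering is used throughout: a ten-membered carbocycle C1–C10 with the C1 ketone, the C3 carbinol, the Z C4=C5 alkene carrying the C15 methyl, the C8 isovalerate and the C10 tertiary carbinol carrying C14. Fused to it is a trans α-methylene γ-lactone built from O6, C7, C11(=C13) and the C12 carbonyl.

A ten-membered ring is the hardest size to close directly, and this one also holds a Z-trisubstituted alkene, so the ring-forming event decides the plan. Of the five stereocentres (3R,6R,7R,8R,10R), C6, C7 and C8 are contiguous and can be relayed from one another. C3 and C10 are insulated from that triad and from each other by C1/C2 and C9, so each must come from the chiral pool or from reagent control.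

Late intermediates tolerate little. The α-methylene lactone accepts nucleophiles, the C3 hydroxyl is β to the C1 ketone (retro-aldol, dehydration), C10-OH/C1=O is an α-ketol, the C6–O bond is allylic and the ester can migrate. None of this survives an organolithium, so C1 must be masked and the ester, lactone carbonyl and free hydroxyls must appear after the skeleton is complete.

The enabling feature is the array C5=C4 / C6(O) / C7 / C11=C13. C6 is an allylic carbinol bonded to a carbon that bears a 1,1-disubstituted alkene, which is the retron of a [2,3]-Wittig shift. Reconnecting O6 to C13, with the alkene moved to C7=C11, turns the carbocycle into a thirteen-membered bis-allylic ether.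

## Retrosynthesis

**End game (35 back to 27).** The bonds cut are the C8–O acyl bond (35 from 34, 34 from 32 and 33), the protecting-group O–Si and O–CH2 bonds, the C1 carbonyl back to a carbinol (31 from 30) and the C12–O6 acyl bond with the C12 oxidation level (30 from 28, 28 from 27). The ester, the ketone and the lactone carbonyl are exactly the groups an organolithium would destroy, so they follow the skeletal step. C1 is carried as a silyl-protected carbinol, not as a ketal: a ketal next to the fully substituted, oxygen-bearing C10 would form and hydrolyse reluctantly, whereas the carbinol is freed by fluoride and oxidised by IBX beside the tertiary hydroxyl. The forward steps must distinguish four silyl or acetal groups, which is arranged by their lability order: TES and primary TBS first, MOM next, TIPS last.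

**Key disconnection (27 back to 25).** C6–C7 is cut, O6–C13 is restored and the alkene returns from C11=C13 to C7=C11. Cutting C6–C7 as an ionic ring closure, or cutting any other ring bond, would demand a direct ten-membered cyclisation. The sigmatropic cut replaces it by a thirteen-membered etherification followed by a transannular contraction, and it delivers C6-OH and the C12 carbinol ready for lactonisation. Ether 25 has no carbocycle and two stereocentres fewer than 27. The forward step needs lithiation at C6, an exo transition state for the anti C6/C7 pair, and bonding on the C7 face dictated by C8.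

**Ether bond (25 back to 21).** The O–C6 bond is cut to the hydroxy allylic chloride 24, which comes from 23, 22 and the ester 21. O–C6 is chosen over O–C13 because a C13 alkoxide would sit next to the C12 silyl ether and invite silyl transfer. The C6 alkoxide has only the C3 ether nearby, and that is made a migration-resistant TIPS group. The forward reaction is an SN2 displacement of a primary allylic chloride under high dilution.

**C2–C3 aldol (21 back to 10 and 16).** Cutting C2–C3 (21 from 20, 19 and 18; 18 from 10 and 16) splits the chain into two pieces of similar size. Because C10 is quaternary, methyl ketone 10 can enolise only toward C2. C3 is set by a chiral boron reagent since no resident centre is close enough to control it. The C3 hydroxyl then directs a syn reduction that masks C1 as a defined carbinol.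

**Z-enal 16 (back to 11).** The C3 formyl carbon is removed (16 from 14), then the PMB group (14 from 13) and the iodine and hydride (13 from 11). Trans-hydroalumination of but-2-yn-1-ol fixes the Z geometry unambiguously. Reduction of a citraconic derivative would leave two similar primary hydroxyls to tell apart.

**C1 ketone and C12 (10 back to 7).** The C1 carbonyl goes back to the vinyl group of 9 (Wacker oxidation), and C12 is cut from C11 (9 from 8, 8 from bromide 7 by Stille coupling). The bromide route places the C12 arm cis to C8 by a stereoretentive coupling, using commercial reagents.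

**C7=C11 and C8–O (7 back to 1).** The C7=C11 double bond and the C8–O bond are cut together (7 from 6 and 5; 5 from aldehyde 3). One operation, an α-aminoxylation followed by a Wittig reaction, sets C8 by catalyst control and the alkene geometry by the stabilised ylide. Aldehyde 3 comes from (R)-linalool 1 via 2 by selective ozonolysis, so C10 comes from the chiral pool.

## Roads not taken

**Alternative 1:** The cut is C7–C11 together with the lactone acyl–O6 bond, on an open C1–C10 chain whose ring would be closed later at C3–C4 from an alkenyl iodide.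
- Forward step: a diethylphosphonoacetate ester on O6 is deprotonated and its carbanion opens a C7–C8 epoxide at C7 (5-exo, inversion). This gives the trans phosphono lactone A1 with C8-OH as the only free hydroxyl; a later Horner–Wadsworth–Emmons methylenation would create the exocyclic alkene.
- Merits: C6, C7 and C8 follow stereospecifically from an epoxy alcohol, the lactone is at its final oxidation level at once, and C8 is unveiled alone for the isovalerate.
- Weak points: a stabilised phosphonoacetate anion opens an unactivated 1,2-disubstituted epoxide reluctantly, and the freed C8 alkoxide can take the acyl group back. Above all, the ten-membered ring must still be closed by adding a Z-trisubstituted alkenyl metal to an aldehyde, in a chain stiffened by the lactone, with C3 formed without a control element.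
- Comparison: this road is better in the certainty of the C6–C8 triad, since the chosen plan leaves the C7 face to a conformational argument. Against that, the chosen plan makes ring closure and C6/C7 formation one event and fixes C3 before any ring exists.

**Alternative 2:** The cut is C8–C9 of the ten-membered ring, paid for by joining C1 to C6 in a six-membered ring.
- Forward step: the potassium alkoxide of a tertiary cyclohexenol, with a 2-silylvinyl group on the carbinol carbon and an isopropenyl group on the neighbouring ring carbon, undergoes an anionic oxy-Cope [3,3] shift. The ring expands by four atoms to an enolate, protonated to cyclodecadienone A2.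
- Merits: it is the shortest access to the carbocycle, needs no high dilution and is a well-tested way to germacrane rings. The Z C4=C5 alkene is inherited from the six-membered ring, and a chair transition state sets C8 (as a silane) and the C1=C10 geometry.
- Weak points: A2 is far from the target's oxidation pattern. C1/C10 arrive as an alkene that must become ketone plus R tertiary carbinol next to a second alkene and an enone. The C6 ketone must be reduced to one epimer, the whole C11–C13 unit attached at C7 with trans control, and the arylsilane oxidised by a protocol whose electrophilic activation the trisubstituted alkenes will not ignore. Cyclodeca-1(10),4-dienes also cyclise transannularly under acid.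
- Comparison: this road is better in step count to the ring and in reliability of the ring-forming step. The chosen plan sets against it that its contraction leaves C6-OH and the C7 side chain at the right oxidation level, with C1, C3, C8 and C10 already oxygenated.

**Alternative 3:** The cut runs the other way: the C1–C5 bond is added, hiding the ten-membered ring in a 5,7-fused guaianolide.
- Forward step: in a 1-hydroxy-3,4-epoxy guaianolide the C1 alkoxide pushes, the C1–C5 bond breaks and the C4–O epoxide bond opens (Grob-type fragmentation). This gives at once the C1 ketone, the Z C4=C5 alkene, the C3 carbinol and the ring, as A3, the C10 silyl ether of the target.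
- Merits: four features arise in one late step, the alkene geometry is fixed stereospecifically, and all earlier stereocontrol rests on rigid bicyclic intermediates.
- Weak points: the fragmentation needs C1–C5 anti-periplanar to C4–O, which an epoxide fused to a cyclopentane reaches only approximately. It must run under base beside the α-methylene lactone and the isovalerate, and its product is a β-alkoxy ketone prone to retro-aldol and elimination under those conditions. The substrate is a fully decorated guaianolide with eight stereocentres, at least as long to make as the target.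
- Comparison: if it worked, this would be the more elegant end game and more secure in alkene geometry. The chosen plan offers a key step of a known reaction class, run before the sensitive groups exist, on a much simpler precursor.

Key step: step 20

Remark 1: germacrane locants (C1–C15 as defined above) are used for all intermediates, acyclic ones included.
Remark 2: C1 is carried as a 1S silyl-protected carbinol that returns to the ketone in step 23; the C7 descriptor changes from S (27, 28) to R (30 onward) by CIP priority only, not by geometry.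
Remark 3: the hand of Ipc2BCl in step 12 is chosen from the usual sense of methyl-ketone boron enolates with Z-enals; C3 would be checked by Mosher ester analysis of 18 and the enantiomeric reagent used if needed.
Remark 4: (tributylstannyl)methanol, ethyl bromo(triphenylphosphoranylidene)acetate, (−)-Ipc2BCl and Me2BBr are taken as commercial reagents.

## Steps

Step 1
Reactants: 1 (R)-(−)-linalool
Product: 2 triethyl{[(3R)-3,7-dimethylocta-1,6-dien-3-yl]oxy}silane
Conditions: TESOTf, 2,6-lutidine, CH2Cl2, −78 to 0 °C
Reagents that add atoms: triethylsilyl trifluoromethanesulfonate, CC[Si](CC)(CC)OS(=O)(=O)C(F)(F)F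
Why: O-silylation of a tertiary alcohol with a silyl triflate; the C10 stereocentre comes from the chiral pool and is untouched.

Step 2
Reactants: 2 silyl ether of linalool
Product: 3 (4R)-4-methyl-4-[(triethylsilyl)oxy]hex-5-enal
Conditions: O3, CH2Cl2/MeOH, −78 °C, Sudan Red 7B end point; then Me2S, −78 °C to rt
Reagents that add atoms: ozone, [O-][O+]=O
Why: Chemoselective ozonolysis; the electron-rich trisubstituted alkene reacts much faster than the vinyl group shielded by the quaternary silyloxy carbon, and the dye marks the end point.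

Step 3
Reactants: 3 aldehyde
Product: 5 ethyl (2Z,4R,6R)-2-bromo-6-methyl-4-[(phenylamino)oxy]-6-[(triethylsilyl)oxy]octa-2,7-dienoate, via α-anilinooxy aldehyde 4 (not isolated)
Conditions: PhNO, L-proline (20 mol %), CHCl3, 4 °C; then Ph3P=C(Br)CO2Et, CH2Cl2, 0 °C to rt
Reagents that add atoms: nitrosobenzene, O=Nc1ccccc1; ethyl bromo(triphenyl-λ5-phosphanylidene)acetate, CCOC(=O)C(Br)=P(c1ccccc1)(c1ccccc1)c1ccccc1
Why: Proline-catalysed α-aminoxylation (O-selective nitroso aldol of the enamine through a hydrogen-bonded transition state; L-proline gives 8R) followed by Wittig olefination in the same flask. The stabilised α-bromo ylide places the ester trans to C8, hence bromine cis to C8 (2Z).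

Step 4
Reactants: 5 anilinooxy bromoenoate
Product: 6 ethyl (2Z,4R,6R)-2-bromo-4-hydroxy-6-methyl-6-[(triethylsilyl)oxy]octa-2,7-dienoate
Conditions: Cu(OAc)2 (30 mol %), EtOH, rt
Reagents that add atoms: none
Why: Copper-catalysed N–O cleavage of an O-alkyl-N-arylhydroxylamine, mild enough for the alkenyl bromide and enoate; the C8–O bond is not broken, so 8R is kept.

Step 5
Reactants: 6 hydroxy bromoenoate
Product: 7 ethyl (2Z,4R,6R)-2-bromo-4-(methoxymethoxy)-6-methyl-6-[(triethylsilyl)oxy]octa-2,7-dienoate
Conditions: MOMCl, i-Pr2NEt, CH2Cl2, 0 °C to rt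
Reagents that add atoms: chloromethyl methyl ether, COCCl
Why: Standard MOM ether formation; MOM is base-stable, slim and lithium-coordinating, which the key step uses, and its trans relation to the ester excludes lactonisation.

Step 6
Reactants: 7 MOM-protected bromoenoate
Product: 8 ethyl (2E,4R,6R)-2-(hydroxymethyl)-4-(methoxymethoxy)-6-methyl-6-[(triethylsilyl)oxy]octa-2,7-dienoate
Conditions: Bu3SnCH2OH, Pd(PPh3)4 (5 mol %), 1,4-dioxane, 90 °C
Reagents that add atoms: (tributylstannyl)methanol, CCCC[Sn](CO)(CCCC)CCCC
Why: Stille hydroxymethylation of an α-bromoacrylate, which adds oxidatively to zerovalent palladium with ease; coupling occurs with retention, so the new C12 arm is cis to C8 and the ester (C13) trans.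

Step 7
Reactants: 8 hydroxymethyl enoate
Product: 9 ethyl (2E,4R,6R)-2-({[tert-butyl(dimethyl)silyl]oxy}methyl)-4-(methoxymethoxy)-6-methyl-6-[(triethylsilyl)oxy]octa-2,7-dienoate
Conditions: TBSCl, imidazole, DMF, 0 °C to rt
Reagents that add atoms: tert-butyldimethylsilyl chloride, CC(C)(C)[Si](C)(C)Cl
Why: Silylation of a primary allylic alcohol; the bulky silyl ether is a poor lithium ligand and is later removed ahead of the C3 ether.

Step 8
Reactants: 9 vinyl enoate
Product: 10 ethyl (2E,4R,6R)-2-({[tert-butyl(dimethyl)silyl]oxy}methyl)-4-(methoxymethoxy)-6-methyl-7-oxo-6-[(triethylsilyl)oxy]oct-2-enoate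
Conditions: PdCl2 (10 mol %), CuCl, O2 (1 atm), DMF/H2O 7:1, rt
Reagents that add atoms: water, O
Why: Tsuji–Wacker oxidation is specific for the terminal alkene and leaves the electron-poor trisubstituted enoate alone; Markovnikov hydroxypalladation gives the methyl ketone, and quaternary C10 cannot epimerise.

Step 9
Reactants: 11 but-2-yn-1-ol
Product: 13 (2Z)-3-iodobut-2-en-1-ol, via cyclic alkenylaluminate 12 (not isolated)
Conditions: NaAlH2(OCH2CH2OMe)2, THF, 0 °C to rt; then I2, −78 to 0 °C
Reagents that add atoms: iodine, II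
Why: Hydroxyl-directed trans-hydroalumination of a propargylic alcohol puts aluminium on C4 in a five-membered aluminate; iodinolysis with retention gives the Z iodide, in which the future C3 and C6 are cis.

Step 10
Reactants: 13 (2Z)-3-iodobut-2-en-1-ol
Product: 14 1-({[(2Z)-3-iodobut-2-en-1-yl]oxy}methyl)-4-methoxybenzene
Conditions: NaH, PMBCl, n-Bu4NI (cat.), THF/DMF, 0 °C to rt
Reagents that add atoms: 4-methoxybenzyl chloride, COc1ccc(CCl)cc1
Why: Williamson benzylation; the PMB ether survives the aldol, hydride and silylation steps and is removed oxidatively at C6 just before macrocyclisation.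

Step 11
Reactants: 14 PMB ether of the Z iodide
Product: 16 (2Z)-4-[(4-methoxybenzyl)oxy]-2-methylbut-2-enal, via alkenyllithium 15 (not isolated)
Conditions: t-BuLi (2.1 equiv), Et2O, −78 °C; then DMF, −78 to 0 °C; aq. NH4Cl
Reagents that add atoms: N,N-dimethylformamide, CN(C)C=O
Why: Iodine–lithium exchange and formylation both proceed with retention at the alkenyl carbon, so the Z geometry is carried into the enal, which is used at once to avoid Z to E isomerisation.

Step 12
Reactants: 10 methyl ketone; 16 Z-enal
Product: 18 ethyl (2E,4R,6R,9R,10Z)-2-({[tert-butyl(dimethyl)silyl]oxy}methyl)-9-hydroxy-12-[(4-methoxybenzyl)oxy]-4-(methoxymethoxy)-6,10-dimethyl-7-oxo-6-[(triethylsilyl)oxy]dodeca-2,10-dienoate, via diisopinocampheylboron enolate 17 (not isolated)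
Conditions: (−)-Ipc2BCl, Et3N, Et2O, 0 °C; then 16, −78 to −20 °C; then pH 7 buffer, MeOH, H2O2, 0 °C
Reagents that add atoms: none
Why: Boron-mediated methyl-ketone aldol; enolisation is possible only toward C2 and the boron enolate does not add to the enoate. The Ipc ligands direct the enolate to the Re face of the enal to give 3R by reagent control, and the cold, weakly basic conditions should preserve the Z-enal.

Step 13
Reactants: 18 β-hydroxy ketone
Product: 19 ethyl (2E,4R,6R,7S,9R,10Z)-2-({[tert-butyl(dimethyl)silyl]oxy}methyl)-7,9-dihydroxy-12-[(4-methoxybenzyl)oxy]-4-(methoxymethoxy)-6,10-dimethyl-6-[(triethylsilyl)oxy]dodeca-2,10-dienoate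
Conditions: Et2BOMe, THF/MeOH 4:1, −78 °C; then NaBH4, −78 °C; MeOH azeotrope
Reagents that add atoms: none
Why: Narasaka–Prasad reduction; the C3 hydroxyl and the ketone form a six-membered boron chelate and external axial hydride delivery gives the 1,3-syn diol (1S). The enoate is not reduced at −78 °C.

Step 14
Reactants: 19 syn-1,3-diol
Product: 20 ethyl (2E,4R,6R,7S,9R,10Z)-2-({[tert-butyl(dimethyl)silyl]oxy}methyl)-7-hydroxy-12-[(4-methoxybenzyl)oxy]-4-(methoxymethoxy)-6,10-dimethyl-6-[(triethylsilyl)oxy]-9-[(triisopropylsilyl)oxy]dodeca-2,10-dienoate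
Conditions: TIPSOTf (1.05 equiv), 2,6-lutidine, CH2Cl2, −78 °C
Reagents that add atoms: triisopropylsilyl trifluoromethanesulfonate, CC(C)[Si](C(C)C)(C(C)C)OS(=O)(=O)C(F)(F)F
Why: Site-selective silylation; the allylic C3 hydroxyl is much less hindered than the C1 hydroxyl next to quaternary C10. TIPS is chosen because it does not migrate to a neighbouring alkoxide and outlasts every later deprotection.

Step 15
Reactants: 20 C1 alcohol
Product: 21 ethyl (2E,4R,6R,7S,9R,10Z)-2-({[tert-butyl(dimethyl)silyl]oxy}methyl)-12-[(4-methoxybenzyl)oxy]-4-(methoxymethoxy)-6,10-dimethyl-6,7-bis[(triethylsilyl)oxy]-9-[(triisopropylsilyl)oxy]dodeca-2,10-dienoate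
Conditions: TESOTf, 2,6-lutidine, CH2Cl2, 0 °C
Reagents that add atoms: triethylsilyl trifluoromethanesulfonate, CC[Si](CC)(CC)OS(=O)(=O)C(F)(F)F
Why: A silyl triflate silylates even the hindered C1 carbinol, completing the masking of the future ketone as a fluoride-labile ether.

Step 16
Reactants: 21 fully protected ester
Product: 22 (2Z,4R,6R,7S,9R,10Z)-2-({[tert-butyl(dimethyl)silyl]oxy}methyl)-12-[(4-methoxybenzyl)oxy]-4-(methoxymethoxy)-6,10-dimethyl-6,7-bis[(triethylsilyl)oxy]-9-[(triisopropylsilyl)oxy]dodeca-2,10-dien-1-ol (C13 allylic alcohol, C8 trans to C13)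
Conditions: i-Bu2AlH (2.5 equiv), CH2Cl2, −78 °C; Rochelle salt
Reagents that add atoms: none
Why: 1,2-Reduction of an α,β-unsaturated ester to the allylic alcohol; the aluminium alkoxide formed does not promote silyl transfer from the neighbouring C12 ether.

Step 17
Reactants: 22 allylic alcohol
Product: 23 C13 allylic chloride of 22 (1S,3R,8R,10R; 4Z; C8 trans to C13; otherwise as 22)
Conditions: NCS, Me2S, CH2Cl2, −20 to 0 °C
Reagents that add atoms: N-chlorosuccinimide, O=C1CCC(=O)N1Cl
Why: Corey–Kim chlorination converts primary allylic alcohols to the chlorides without allylic transposition and under conditions that spare silyl, MOM and PMB ethers.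

Step 18
Reactants: 23 allylic chloride
Product: 24 hydroxy chloride: 23 with the C6 PMB ether replaced by a free hydroxyl
Conditions: DDQ, CH2Cl2/pH 7 buffer 10:1, 0 °C
Reagents that add atoms: none
Why: Oxidative PMB removal under neutral conditions leaves the allylic chloride and all silyl and acetal groups intact.

Step 19
Reactants: 24 hydroxy chloride
Product: 25 (3Z,5R,7R,8S,10R,11Z)-3-({[tert-butyl(dimethyl)silyl]oxy}methyl)-5-(methoxymethoxy)-7,11-dimethyl-7,8-bis[(triethylsilyl)oxy]-10-[(triisopropylsilyl)oxy]-1-oxacyclotrideca-3,11-diene (thirteen-membered ether, O joins C6 and C13; C8 trans to C13 on C7=C11; 4Z)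
Conditions: NaH, n-Bu4NI (cat.), THF, syringe-pump addition to 2 mM, 0 to 40 °C
Reagents that add atoms: none
Why: Intramolecular Williamson etherification; thirteen-membered bis-allylic ethers of this kind are known to close this way under dilution. A primary allylic alkoxide displaces a primary allylic halide by SN2, and the only silyl ether within reach of the alkoxide is the non-migrating TIPS group.

Step 20
Reactants: 25 thirteen-membered bis-allylic ether
Product: 27 (1R,2Z,4R,6S,7R,9R,10S)-10-(3-{[tert-butyl(dimethyl)silyl]oxy}prop-1-en-2-yl)-9-(methoxymethoxy)-3,7-dimethyl-6,7-bis[(triethylsilyl)oxy]-4-[(triisopropylsilyl)oxy]cyclodec-2-en-1-ol (germacrane locants: 1S,3R,6R,7S,8R,10R; C6-OH), via C6-lithiated ether 26 (not isolated)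
Conditions: n-BuLi (1.5 equiv), THF, −78 °C; then aq. NH4Cl
Reagents that add atoms: none
Why: n-BuLi removes a C6 proton, allylic to C4=C5 and α to the ring oxygen, to give α-oxyallyllithium 26; its carbon bonds to C7 while O–C13 breaks and C11=C13 forms, a concerted suprafacial six-electron [2,3]-Wittig shift through a five-membered envelope. The closest known reaction type is the [2,3]-Wittig ring contraction of thirteen-membered bis-allylic cyclic ethers to cyclodecenols used for germacranes. The ten-membered carbocycle closes transannularly, thirteen ring atoms contracting to ten inside that five-membered transition-state array, so no separate medium-ring cyclisation is needed. The C6/C7 relationship follows from the alkene geometry (C8 trans to C13) and the exo placement of the C5 vinyl group, which the C12 substituent on C11 reinforces; this gives the anti pair that becomes the trans-lactone. The absolute sense at C7 is set by C8: allylic 1,3-strain with C12 holds the C8–H bond in the alkene plane, and the ring branch C9 cannot lie on the bonding face because it would meet the exo C5 in a syn-pentane contact, so C9 takes the far face and the slim, lithium-coordinating OMOM group the bonding face, which translates 8R into 6R,7S. The step needs lithiation at C6 and not at C13 or C12, and rearrangement faster than 1,4-elimination of an allylic oxygen; C13 is flanked by fully substituted C11 and its shift would have to build a quaternary C4, the bulky silyl ethers at C12 and C3 are poor lithium ligands, and at −78 °C the sigmatropic shift is expected to outrun alkoxide loss.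

Step 21
Reactants: 27 ring-contracted alcohol
Product: 28 (1R,2Z,4R,6S,7R,9R,10S)-10-(3-hydroxyprop-1-en-2-yl)-9-(methoxymethoxy)-3,7-dimethyl-4-[(triisopropylsilyl)oxy]cyclodec-2-ene-1,6,7-triol (germacrane locants: free OH at C1, C6, C10, C12)
Conditions: HF·pyridine, pyridine, THF, 0 °C to rt
Reagents that add atoms: none
Why: Graded fluoride desilylation; the primary TBS ether and both TES ethers are cleaved, whereas the secondary TIPS ether and the MOM ether are stable under these conditions.

Step 22
Reactants: 28 tetraol
Product: 30 (1S,3R,4Z,6R,7R,8R,10R)-1,10-dihydroxy-8-(methoxymethoxy)-3-[(triisopropylsilyl)oxy]germacra-4,11(13)-dien-12,6-olide, via lactol 29 (not isolated)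
Conditions: activated MnO2 (excess), CH2Cl2, rt
Reagents that add atoms: none
Why: Oxidative lactonisation of a 2-methylene-1,4-diol: MnO2 oxidises the primary allylic C12 hydroxyl to the enal, the C6 hydroxyl closes the five-membered lactol 29 (an allylic hemiacetal), and MnO2 oxidises it on to the lactone. The saturated C1/C10 diol is inert to MnO2, and the trans fusion follows from the C6/C7 configuration of step 20.

Step 23
Reactants: 30 hydroxy lactone
Product: 31 (3R,4Z,6R,7R,8R,10R)-10-hydroxy-8-(methoxymethoxy)-1-oxo-3-[(triisopropylsilyl)oxy]germacra-4,11(13)-dien-12,6-olide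
Conditions: IBX, DMSO, rt
Reagents that add atoms: none
Why: IBX oxidises the hindered secondary C1 carbinol to the ketone and, unlike glycol-cleaving oxidants, leaves the bond to the adjacent tertiary carbinol intact; the auxiliary C1 stereocentre is erased.

Step 24
Reactants: 31 keto lactone
Product: 32 (3R,4Z,6R,7R,8R,10R)-8,10-dihydroxy-1-oxo-3-[(triisopropylsilyl)oxy]germacra-4,11(13)-dien-12,6-olide
Conditions: Me2BBr, CH2Cl2, −78 °C; then aq. NaHCO3/THF
Reagents that add atoms: none
Why: Dimethylboron bromide cleaves MOM ethers at −78 °C via the bromomethyl ether, hydrolysed on work-up; silyl ethers, lactones and ketones tolerate the reagent at that temperature, and no thiol is involved that could add to the methylene lactone.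

Step 25
Reactants: 32 C8 alcohol; 33 isovaleryl chloride (3-methylbutanoyl chloride)
Product: 34 (3R,4Z,6R,7R,8R,10R)-10-hydroxy-8-[(3-methylbutanoyl)oxy]-1-oxo-3-[(triisopropylsilyl)oxy]germacra-4,11(13)-dien-12,6-olide
Conditions: pyridine, DMAP (cat.), CH2Cl2, 0 °C
Reagents that add atoms: none
Why: Acylation of the only secondary hydroxyl; the tertiary C10 hydroxyl does not react under these conditions, and the C8–O bond is not broken, so 8R is kept.

Step 26
Reactants: 34 silyl-protected ester
Product: 35 (3R,4Z,6R,7R,8R,10R)-3,10-dihydroxy-8-[(3-methylbutanoyl)oxy]-1-oxogermacra-4,11(13)-dien-12,6-olide (target)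
Conditions: HF·pyridine, THF, 0 °C to rt
Reagents that add atoms: none
Why: Fluoride-mediated cleavage of the allylic TIPS ether under acidic, non-nucleophilic conditions that spare the α-methylene lactone, the ester and the β-hydroxy ketone that is set free.

## Compound list

1 | (R)-(−)-linalool, (3R)-3,7-dimethylocta-1,6-dien-3-ol | C=C[C@](C)(O)CCC=C(C)C | starting material
2 | triethyl{[(3R)-3,7-dimethylocta-1,6-dien-3-yl]oxy}silane | C=C[C@](C)(O[Si](CC)(CC)CC)CCC=C(C)C | intermediate
3 | (4R)-4-methyl-4-[(triethylsilyl)oxy]hex-5-enal | C=C[C@](C)(O[Si](CC)(CC)CC)CCC=O | intermediate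
4 | (2R,4R)-4-methyl-2-[(phenylamino)oxy]-4-[(triethylsilyl)oxy]hex-5-enal | O=C[C@H](ONc1ccccc1)C[C@@](C)(O[Si](CC)(CC)CC)C=C | intermediate (not isolated)
5 | ethyl (2Z,4R,6R)-2-bromo-6-methyl-4-[(phenylamino)oxy]-6-[(triethylsilyl)oxy]octa-2,7-dienoate | CCOC(=O)/C(Br)=C/[C@H](ONc1ccccc1)C[C@@](C)(O[Si](CC)(CC)CC)C=C | intermediate
6 | ethyl (2Z,4R,6R)-2-bromo-4-hydroxy-6-methyl-6-[(triethylsilyl)oxy]octa-2,7-dienoate | CCOC(=O)/C(Br)=C/[C@H](O)C[C@@](C)(O[Si](CC)(CC)CC)C=C | intermediate
7 | ethyl (2Z,4R,6R)-2-bromo-4-(methoxymethoxy)-6-methyl-6-[(triethylsilyl)oxy]octa-2,7-dienoate | CCOC(=O)/C(Br)=C/[C@H](OCOC)C[C@@](C)(O[Si](CC)(CC)CC)C=C | intermediate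
8 | ethyl (2E,4R,6R)-2-(hydroxymethyl)-4-(methoxymethoxy)-6-methyl-6-[(triethylsilyl)oxy]octa-2,7-dienoate | CCOC(=O)/C(CO)=C/[C@H](OCOC)C[C@@](C)(O[Si](CC)(CC)CC)C=C | intermediate
9 | ethyl (2E,4R,6R)-2-({[tert-butyl(dimethyl)silyl]oxy}methyl)-4-(methoxymethoxy)-6-methyl-6-[(triethylsilyl)oxy]octa-2,7-dienoate | CCOC(=O)/C(CO[Si](C)(C)C(C)(C)C)=C/[C@H](OCOC)C[C@@](C)(O[Si](CC)(CC)CC)C=C | intermediate
10 | ethyl (2E,4R,6R)-2-({[tert-butyl(dimethyl)silyl]oxy}methyl)-4-(methoxymethoxy)-6-methyl-7-oxo-6-[(triethylsilyl)oxy]oct-2-enoate | CCOC(=O)/C(CO[Si](C)(C)C(C)(C)C)=C/[C@H](OCOC)C[C@@](C)(O[Si](CC)(CC)CC)C(C)=O | intermediate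
11 | but-2-yn-1-ol | CC#CCO | starting material
12 | cyclic alkenylaluminate of 11 (sodium salt; Al on C4 and O-bound, two 2-methoxyethoxy ligands) | CC1=CCO[Al-]1(OCCOC)OCCOC.[Na+] | intermediate (not isolated)
13 | (2Z)-3-iodobut-2-en-1-ol | C/C(I)=C/CO | intermediate
14 | 1-({[(2Z)-3-iodobut-2-en-1-yl]oxy}methyl)-4-methoxybenzene | C/C(I)=C/COCc1ccc(OC)cc1 | intermediate
15 | {(2E)-4-[(4-methoxybenzyl)oxy]but-2-en-2-yl}lithium | [Li]/C(C)=C\COCc1ccc(OC)cc1 | intermediate (not isolated)
16 | (2Z)-4-[(4-methoxybenzyl)oxy]-2-methylbut-2-enal | O=C/C(C)=C\COCc1ccc(OC)cc1 | intermediate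
17 | diisopinocampheylboron enolate of 10 (C1–O–B(Ipc)2, C1=C2 methylene) | CCOC(=O)/C(CO[Si](C)(C)C(C)(C)C)=C/[C@H](OCOC)C[C@@](C)(O[Si](CC)(CC)CC)C(=C)OB([C@@H]1C[C@@H]2C[C@H]([C@H]1C)C2(C)C)[C@@H]1C[C@@H]2C[C@H]([C@H]1C)C2(C)C | intermediate (not isolated)
18 | ethyl (2E,4R,6R,9R,10Z)-2-({[tert-butyl(dimethyl)silyl]oxy}methyl)-9-hydroxy-12-[(4-methoxybenzyl)oxy]-4-(methoxymethoxy)-6,10-dimethyl-7-oxo-6-[(triethylsilyl)oxy]dodeca-2,10-dienoate | CCOC(=O)/C(CO[Si](C)(C)C(C)(C)C)=C/[C@H](OCOC)C[C@@](C)(O[Si](CC)(CC)CC)C(=O)C[C@@H](O)/C(C)=C\COCc1ccc(OC)cc1 | intermediate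
19 | ethyl (2E,4R,6R,7S,9R,10Z)-2-({[tert-butyl(dimethyl)silyl]oxy}methyl)-7,9-dihydroxy-12-[(4-methoxybenzyl)oxy]-4-(methoxymethoxy)-6,10-dimethyl-6-[(triethylsilyl)oxy]dodeca-2,10-dienoate | CCOC(=O)/C(CO[Si](C)(C)C(C)(C)C)=C/[C@H](OCOC)C[C@@](C)(O[Si](CC)(CC)CC)[C@@H](O)C[C@@H](O)/C(C)=C\COCc1ccc(OC)cc1 | intermediate
20 | ethyl (2E,4R,6R,7S,9R,10Z)-2-({[tert-butyl(dimethyl)silyl]oxy}methyl)-7-hydroxy-12-[(4-methoxybenzyl)oxy]-4-(methoxymethoxy)-6,10-dimethyl-6-[(triethylsilyl)oxy]-9-[(triisopropylsilyl)oxy]dodeca-2,10-dienoate | CCOC(=O)/C(CO[Si](C)(C)C(C)(C)C)=C/[C@H](OCOC)C[C@@](C)(O[Si](CC)(CC)CC)[C@@H](O)C[C@@H](O[Si](C(C)C)(C(C)C)C(C)C)/C(C)=C\COCc1ccc(OC)cc1 | intermediate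
21 | ethyl (2E,4R,6R,7S,9R,10Z)-2-({[tert-butyl(dimethyl)silyl]oxy}methyl)-12-[(4-methoxybenzyl)oxy]-4-(methoxymethoxy)-6,10-dimethyl-6,7-bis[(triethylsilyl)oxy]-9-[(triisopropylsilyl)oxy]dodeca-2,10-dienoate | CCOC(=O)/C(CO[Si](C)(C)C(C)(C)C)=C/[C@H](OCOC)C[C@@](C)(O[Si](CC)(CC)CC)[C@@H](O[Si](CC)(CC)CC)C[C@@H](O[Si](C(C)C)(C(C)C)C(C)C)/C(C)=C\COCc1ccc(OC)cc1 | intermediate
22 | (2Z,4R,6R,7S,9R,10Z)-2-({[tert-butyl(dimethyl)silyl]oxy}methyl)-12-[(4-methoxybenzyl)oxy]-4-(methoxymethoxy)-6,10-dimethyl-6,7-bis[(triethylsilyl)oxy]-9-[(triisopropylsilyl)oxy]dodeca-2,10-dien-1-ol | OC/C(CO[Si](C)(C)C(C)(C)C)=C/[C@H](OCOC)C[C@@](C)(O[Si](CC)(CC)CC)[C@@H](O[Si](CC)(CC)CC)C[C@@H](O[Si](C(C)C)(C(C)C)C(C)C)/C(C)=C\COCc1ccc(OC)cc1 | intermediate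
23 | C13 allylic chloride of 22 (germacrane locants 1S,3R,8R,10R; 4Z; C8 trans to C13; C6-OPMB) | ClC/C(CO[Si](C)(C)C(C)(C)C)=C/[C@H](OCOC)C[C@@](C)(O[Si](CC)(CC)CC)[C@@H](O[Si](CC)(CC)CC)C[C@@H](O[Si](C(C)C)(C(C)C)C(C)C)/C(C)=C\COCc1ccc(OC)cc1 | intermediate
24 | C6 alcohol, C13 chloride (23 without the PMB group) | ClC/C(CO[Si](C)(C)C(C)(C)C)=C/[C@H](OCOC)C[C@@](C)(O[Si](CC)(CC)CC)[C@@H](O[Si](CC)(CC)CC)C[C@@H](O[Si](C(C)C)(C(C)C)C(C)C)/C(C)=C\CO | intermediate
25 | (3Z,5R,7R,8S,10R,11Z)-3-({[tert-butyl(dimethyl)silyl]oxy}methyl)-5-(methoxymethoxy)-7,11-dimethyl-7,8-bis[(triethylsilyl)oxy]-10-[(triisopropylsilyl)oxy]-1-oxacyclotrideca-3,11-diene | O1C/C(CO[Si](C)(C)C(C)(C)C)=C/[C@H](OCOC)C[C@@](C)(O[Si](CC)(CC)CC)[C@@H](O[Si](CC)(CC)CC)C[C@@H](O[Si](C(C)C)(C(C)C)C(C)C)/C(C)=C\C1 | intermediate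
26 | C6-lithio derivative of 25 (α-oxyallyllithium, C6 configuration labile) | O1C/C(CO[Si](C)(C)C(C)(C)C)=C/[C@H](OCOC)C[C@@](C)(O[Si](CC)(CC)CC)[C@@H](O[Si](CC)(CC)CC)C[C@@H](O[Si](C(C)C)(C(C)C)C(C)C)/C(C)=C\C1[Li] | intermediate (not isolated)
27 | (1R,2Z,4R,6S,7R,9R,10S)-10-(3-{[tert-butyl(dimethyl)silyl]oxy}prop-1-en-2-yl)-9-(methoxymethoxy)-3,7-dimethyl-6,7-bis[(triethylsilyl)oxy]-4-[(triisopropylsilyl)oxy]cyclodec-2-en-1-ol | C=C(CO[Si](C)(C)C(C)(C)C)[C@H]1[C@H](O)/C=C(/C)[C@H](O[Si](C(C)C)(C(C)C)C(C)C)C[C@H](O[Si](CC)(CC)CC)[C@](C)(O[Si](CC)(CC)CC)C[C@H]1OCOC | intermediate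
28 | (1R,2Z,4R,6S,7R,9R,10S)-10-(3-hydroxyprop-1-en-2-yl)-9-(methoxymethoxy)-3,7-dimethyl-4-[(triisopropylsilyl)oxy]cyclodec-2-ene-1,6,7-triol | C=C(CO)[C@H]1[C@H](O)/C=C(/C)[C@H](O[Si](C(C)C)(C(C)C)C(C)C)C[C@H](O)[C@](C)(O)C[C@H]1OCOC | intermediate
29 | 12-hydroxy lactol corresponding to 30 (C12 epimers) | C=C1C(O)O[C@@H]2/C=C(/C)[C@H](O[Si](C(C)C)(C(C)C)C(C)C)C[C@H](O)[C@](C)(O)C[C@@H](OCOC)[C@@H]12 | intermediate (not isolated)
30 | (1S,3R,4Z,6R,7R,8R,10R)-1,10-dihydroxy-8-(methoxymethoxy)-3-[(triisopropylsilyl)oxy]germacra-4,11(13)-dien-12,6-olide | C=C1C(=O)O[C@@H]2/C=C(/C)[C@H](O[Si](C(C)C)(C(C)C)C(C)C)C[C@H](O)[C@](C)(O)C[C@@H](OCOC)[C@@H]12 | intermediate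
31 | (3R,4Z,6R,7R,8R,10R)-10-hydroxy-8-(methoxymethoxy)-1-oxo-3-[(triisopropylsilyl)oxy]germacra-4,11(13)-dien-12,6-olide | C=C1C(=O)O[C@@H]2/C=C(/C)[C@H](O[Si](C(C)C)(C(C)C)C(C)C)CC(=O)[C@](C)(O)C[C@@H](OCOC)[C@@H]12 | intermediate
32 | (3R,4Z,6R,7R,8R,10R)-8,10-dihydroxy-1-oxo-3-[(triisopropylsilyl)oxy]germacra-4,11(13)-dien-12,6-olide | C=C1C(=O)O[C@@H]2/C=C(/C)[C@H](O[Si](C(C)C)(C(C)C)C(C)C)CC(=O)[C@](C)(O)C[C@@H](O)[C@@H]12 | intermediate
33 | isovaleryl chloride (3-methylbutanoyl chloride) | CC(C)CC(=O)Cl | starting material
34 | (3R,4Z,6R,7R,8R,10R)-10-hydroxy-8-[(3-methylbutanoyl)oxy]-1-oxo-3-[(triisopropylsilyl)oxy]germacra-4,11(13)-dien-12,6-olide | C=C1C(=O)O[C@@H]2/C=C(/C)[C@H](O[Si](C(C)C)(C(C)C)C(C)C)CC(=O)[C@](C)(O)C[C@@H](OC(=O)CC(C)C)[C@@H]12 | intermediate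
35 | (3R,4Z,6R,7R,8R,10R)-3,10-dihydroxy-8-[(3-methylbutanoyl)oxy]-1-oxogermacra-4,11(13)-dien-12,6-olide | C=C1C(=O)O[C@@H]2/C=C(/C)[C@H](O)CC(=O)[C@](C)(O)C[C@@H](OC(=O)CC(C)C)[C@@H]12 | target

## Step count and least certain steps

Total: 26 steps. Longest linear sequence: 23 steps (steps 1–8 and 12–26 from linalool); the enal branch (steps 9–11) adds 3.

**Step 20 (key step).** What may go wrong: lithiation at C13 or C12 in place of C6, followed by 1,4-elimination of the C8 alkoxide; loss of the C3 silyloxide from the C6 allyl anion before it rearranges; or bonding on the other face of C7=C11 if the ring overrides the allylic-strain model. Fallback: set out from 24. Oxidation with MnO2 would give the Z-enal chloride F1. CrCl2 (divalent chromium) with LiI in THF at high dilution would then add the allylchromium formed at C13 through its γ-carbon C7 to the C6 aldehyde (intramolecular Nozaki–Hiyama allylation, chair transition state, anti C6/C7). This forms the same C6–C7 bond, the C11=C13 methylene and the ten-membered ring without a strong base, and rejoins the route at 27.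

**Step 19.** What may go wrong: intermolecular etherification to dimers and oligomers, dehydrochlorination of the allylic chloride by the alkoxide, or silyl transfer to the C6 alkoxide. Fallback: set out from 22. Methyl chloroformate and pyridine would give the allylic methyl carbonate F2, and DDQ the hydroxy carbonate F3. Pd(PPh3)4 (zerovalent palladium) in dilute THF would ionise the carbonate and let the C6 hydroxyl, deprotonated by the released methoxide, attack the less hindered C13 terminus of the π-allyl complex (intramolecular Tsuji–Trost etherification), returning to 25.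

**Step 12.** What may go wrong: isomerisation of the Z-enal to the E-isomer under the amine, or incomplete facial discrimination by the Ipc ligands, which are only moderately selective with methyl ketones, giving C3 epimers. Fallback: set out from 10. TMSOTf and Et3N would give the trimethylsilyl enol ether F4, which would be added to 16 in a catalytic enantioselective Mukaiyama aldol reaction under a chiral oxazaborolidinone Lewis acid (open transition state, catalyst control), returning to 18 after mild acidic work-up.

**Step 8.** What may go wrong: anti-Markovnikov hydroxypalladation steered by the allylic oxygen (aldehyde formation), or slow turnover next to the quaternary carbon with erosion of acid-labile silyl ethers. Fallback: set out from 9. Oxymercuration (Hg(OAc)2, THF/H2O) would give the hydroxyalkylmercury acetate F5, NaBH4/NaOH the secondary alcohol F6 (Markovnikov hydration, C1 epimers), and Dess–Martin periodinane the ketone, returning to 10.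

**Step 3.** What may go wrong: the α-bromo ylide olefinates more slowly than the unsubstituted ylide, so the labile aminooxy aldehyde may epimerise at C8, eliminate or oligomerise first, and the alkene geometry may erode. Fallback: set out from 3. Organocatalytic α-benzoyloxylation (dibenzoyl peroxide, a diarylprolinol silyl ether of the hand that gives 8R) would give the isolable benzoate aldehyde F7, the same Wittig reagent the benzoate bromoenoate F8, and ethanolysis (K2CO3, EtOH, 0 °C) would return to 6.

## Further compounds

F1 | step 20 | Z-enal chloride (C6 aldehyde of 24) | ClC/C(CO[Si](C)(C)C(C)(C)C)=C/[C@H](OCOC)C[C@@](C)(O[Si](CC)(CC)CC)[C@@H](O[Si](CC)(CC)CC)C[C@@H](O[Si](C(C)C)(C(C)C)C(C)C)/C(C)=C\C=O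
F2 | step 19 | C13 methyl carbonate of 22 | COC(=O)OC/C(CO[Si](C)(C)C(C)(C)C)=C/[C@H](OCOC)C[C@@](C)(O[Si](CC)(CC)CC)[C@@H](O[Si](CC)(CC)CC)C[C@@H](O[Si](C(C)C)(C(C)C)C(C)C)/C(C)=C\COCc1ccc(OC)cc1
F3 | step 19 | C6-hydroxy C13 methyl carbonate | COC(=O)OC/C(CO[Si](C)(C)C(C)(C)C)=C/[C@H](OCOC)C[C@@](C)(O[Si](CC)(CC)CC)[C@@H](O[Si](CC)(CC)CC)C[C@@H](O[Si](C(C)C)(C(C)C)C(C)C)/C(C)=C\CO
F4 | step 12 | trimethylsilyl enol ether of 10 | CCOC(=O)/C(CO[Si](C)(C)C(C)(C)C)=C/[C@H](OCOC)C[C@@](C)(O[Si](CC)(CC)CC)C(=C)O[Si](C)(C)C
F5 | step 8 | ethyl (2E,4R,6R)-8-(acetoxymercurio)-2-({[tert-butyl(dimethyl)silyl]oxy}methyl)-7-hydroxy-4-(methoxymethoxy)-6-methyl-6-[(triethylsilyl)oxy]oct-2-enoate (C7 epimers) | CCOC(=O)/C(CO[Si](C)(C)C(C)(C)C)=C/[C@H](OCOC)C[C@@](C)(O[Si](CC)(CC)CC)C(O)C[Hg]OC(C)=O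
F6 | step 8 | ethyl (2E,4R,6R)-2-({[tert-butyl(dimethyl)silyl]oxy}methyl)-7-hydroxy-4-(methoxymethoxy)-6-methyl-6-[(triethylsilyl)oxy]oct-2-enoate (C7 epimers) | CCOC(=O)/C(CO[Si](C)(C)C(C)(C)C)=C/[C@H](OCOC)C[C@@](C)(O[Si](CC)(CC)CC)C(C)O
F7 | step 3 | (2R,4R)-4-methyl-1-oxo-4-[(triethylsilyl)oxy]hex-5-en-2-yl benzoate | O=C[C@H](OC(=O)c1ccccc1)C[C@@](C)(O[Si](CC)(CC)CC)C=C
F8 | step 3 | ethyl (2Z,4R,6R)-4-(benzoyloxy)-2-bromo-6-methyl-6-[(triethylsilyl)oxy]octa-2,7-dienoate | CCOC(=O)/C(Br)=C/[C@H](OC(=O)c1ccccc1)C[C@@](C)(O[Si](CC)(CC)CC)C=C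
A1 | alternative 1 | trans α-(diethoxyphosphoryl) γ-lactone with free C8 hydroxyl, open C1–C5 chain ending in a Z alkenyl iodide | I/C(C)=C\[C@H]1OC(=O)[C@@H](P(=O)(OCC)OCC)[C@@H]1[C@H](O)C[C@@](C)(O[Si](CC)(CC)CC)C1(OCCO1)CCO[Si](C)(C)C(C)(C)C
A2 | alternative 2 | (4Z,1(10)E)-3-[(tert-butyldimethylsilyl)oxy]-8-[dimethyl(phenyl)silyl]germacra-1(10),4-dien-6-one (cyclodecadienone) | O=C1/C=C(/C)[C@H](O[Si](C)(C)C(C)(C)C)C/C=C(\C)C[C@@H]([Si](C)(C)c2ccccc2)C1
A3 | alternative 3 | C10 triethylsilyl ether of the target | C=C1C(=O)O[C@@H]2/C=C(/C)[C@H](O)CC(=O)[C@](C)(O[Si](CC)(CC)CC)C[C@@H](OC(=O)CC(C)C)[C@@H]12
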